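**Retrosynthetic overview**

1. Numbering: O1, C2(=O), C3, C4(Br), C5(=C6HBr) in the furan-2(5H)-one ring; C1' is the acetoxy carbon. The only ring is closed last, through O1–C5, by 5-exo-dig anti bromolactonisation of a 3-bromo-2-en-4-ynoic acid, which also puts the C6 bromine trans to O1.
2. The C2 carboxyl is unmasked from a vinyl group (ozonolysis, then Pinnick oxidation).
3. The strategy rests on the tetrasubstituted C3=C4 ring alkene, which has C1' and the C4 bromine on one side and the ring carbons C2 and C5 on the other. It is cut at C2–C3 and C4–Br: alkoxide-directed anti vinylmagnesiation of an (R)-diynol, then bromination of the C–Mg bond.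
4. The diynol comes from butanal and mono-silylated butadiyne by catalytic asymmetric alkynylation, which sets C1'.

Key step: step 3

Remark (assumption): the target is taken as drawn, 1'R with the C6 bromine trans to O1 (5E). The ProPhenol enantiomer that gives Si-face alkynyl transfer is assumed to be (S,S); the configuration of 6 is to be checked by Mosher ester analysis and the antipodal ligand used if the sense is opposite. Octane numbering of 6–13 maps onto the target as C4 = C1', C5 = C3, C6 = C4, C7 = C5, C8 = C6.

**Step 1**
Reactants: 1 1,4-bis(trimethylsilyl)buta-1,3-diyne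
Product: 3 buta-1,3-diynyl(trimethyl)silane, via lithium (trimethylsilyl)butadiynide 2 (not isolated)
Conditions: MeLi·LiBr (1.0 equiv), Et2O, 0 °C → rt; cold 1 M HCl; ether exchanged for toluene by careful distillation, kept as a stock solution
Reagents that add atoms: none
Why: Methyllithium attacks one silicon of 1 and expels the alkynyl anion (nucleophilic Si–C(sp) cleavage, a standard selective monodesilylation, since the lithium diynide 2 resists a second attack), and protonation gives 3.

**Step 2**
Reactants: 3 buta-1,3-diynyl(trimethyl)silane (2.5 equiv); 4 butanal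
Product: 6 (4R)-8-(trimethylsilyl)octa-5,7-diyn-4-ol, via methylzinc diynide 5 (not isolated)
Conditions: Me2Zn (3 equiv), (S,S)-ProPhenol (20 mol%), Ph3PO (40 mol%), toluene, 0 °C; then 4 added slowly, 4 °C; 1 M HCl work-up
Reagents that add atoms: none
Why: Zinc–ProPhenol catalysed asymmetric alkynylation: Me2Zn zincates the acidic diyne C–H to 5, and the dinuclear zinc–ProPhenol complex binds aldehyde and alkynylzinc and delivers the diynyl group to the Si face of butanal, which sets C4 as R (the later C1').

**Step 3**
Reactants: 6 (4R)-8-(trimethylsilyl)octa-5,7-diyn-4-ol; 7 vinylmagnesium chloride; 8 N-bromosuccinimide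
Product: 11 (4R,5Z)-6-bromo-5-ethenyl-8-(trimethylsilyl)oct-5-en-7-yn-4-ol, via chloromagnesium alkoxide 9 (not isolated), via oxamagnesacycle chelate 10 (not isolated)
Conditions: 7 (2.5 equiv, THF solution), THF/toluene, 0 → 45 °C; then 8 (3 equiv) in THF, −78 → −20 °C; cold 1 M HCl
Reagents that add atoms: vinylmagnesium chloride (7), C=C[Mg]Cl; N-bromosuccinimide (8), O=C1CCC(=O)N1Br
Why: The first equivalent of 7 deprotonates 6 to the alkoxide 9 with loss of ethene, and a second equivalent, held at the alkoxide magnesium, transfers its vinyl group to the proximal alkyne carbon C5 while magnesium bonds to C6 from the opposite face, giving the five-membered oxamagnesacycle 10 (anti carbomagnesiation; the closest known reaction type is the magnesium-mediated anti addition of vinyl Grignard reagents to propargylic alcohols with electrophilic capture of the chelated alkenylmagnesium). NBS then cleaves the C6–Mg bond with retention at the sp2 carbon, so bromine ends cis to the carbinol carbon and the silylalkynyl arm cis to the new vinyl group, the 5Z geometry that becomes the C3=C4 ring alkene. No ring of the target closes here; the only ring is the transient chelate, closed through O–Mg–C6 as the C5–vinyl bond forms. No stereocentre is created, and the C4 centre is carried through as its alkoxide, which has no path to epimerisation under these conditions. The step needs regioselectivity (carbon to C5, metal to C6), anti geometry and site selectivity between the two alkynes: only the adjacent alkyne can form the five-membered chelate, the alkynyl substituent on C6 stabilises the developing carbanion there, and the silyl cap shields the remote triple bond.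

**Step 4**
Reactants: 11 (4R,5Z)-6-bromo-5-ethenyl-8-(trimethylsilyl)oct-5-en-7-yn-4-ol
Product: 12 (4R,5Z)-6-bromo-5-ethenyloct-5-en-7-yn-4-ol
Conditions: K2CO3 (0.2 equiv), MeOH, 0 °C
Reagents that add atoms: none
Why: Methoxide-catalysed protodesilylation of the alkynylsilane is done here, on the free alcohol, so that no acetate or carboxylic acid meets base later; the tetrasubstituted bromoalkene has no β-hydrogen for elimination.

**Step 5**
Reactants: 12 (4R,5Z)-6-bromo-5-ethenyloct-5-en-7-yn-4-ol
Product: 13 (4R,5Z)-6-bromo-5-ethenyloct-5-en-7-yn-4-yl acetate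
Conditions: Ac2O, pyridine, DMAP (cat.), CH2Cl2, 0 °C → rt
Reagents that add atoms: acetic anhydride, CC(=O)OC(C)=O
Why: DMAP-catalysed O-acylation of the secondary allylic alcohol proceeds with retention at C4 and installs the acetate of the target before any oxidation.

**Step 6**
Reactants: 13 (4R,5Z)-6-bromo-5-ethenyloct-5-en-7-yn-4-yl acetate
Product: 15 (2E)-2-[(1R)-1-acetoxybutyl]-3-bromopent-2-en-4-ynal, via secondary ozonide 14 (not isolated)
Conditions: O3/O2, CH2Cl2, −78 °C, Sudan Red 7B end point; then Me2S (excess), −78 °C → rt; used crude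
Reagents that add atoms: ozone, [O-][O+]=O
Why: Ozonolysis with reductive work-up (Criegee mechanism): the electrophilic oxidant should cleave the monosubstituted vinyl group in preference to the tetrasubstituted alkene, which is hindered and deactivated by bromine and the alkynyl group, and to the alkyne, and the indicator stops the reaction at one equivalent.

**Step 7**
Reactants: 15 (2E)-2-[(1R)-1-acetoxybutyl]-3-bromopent-2-en-4-ynal
Product: 16 (2E)-2-[(1R)-1-acetoxybutyl]-3-bromopent-2-en-4-ynoic acid
Conditions: NaClO2, NaH2PO4, 2-methylbut-2-ene, t-BuOH/H2O, 0 °C → rt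
Reagents that add atoms: sodium chlorite, [Na+].[O-]Cl=O
Why: Pinnick oxidation converts the enal to the acid without touching alkene geometry, alkyne, acetate or the C1' centre, and 2-methylbut-2-ene removes HOCl so that no halolactonisation starts early.

**Step 8**
Reactants: 16 (2E)-2-[(1R)-1-acetoxybutyl]-3-bromopent-2-en-4-ynoic acid; 8 N-bromosuccinimide
Product: 17 acetoxyfimbrolide, (1R)-1-[(5E)-4-bromo-5-(bromomethylidene)-2-oxo-2,5-dihydrofuran-3-yl]butyl acetate
Conditions: 8 (1.1 equiv), KHCO3 (0.2 equiv), Bu4NOH (5 mol%), CH2Cl2/H2O, 0 °C → rt, dark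
Reagents that add atoms: N-bromosuccinimide (8), O=C1CCC(=O)N1Br
Why: Bromolactonisation of a 2-en-4-ynoic acid: the carboxylate held cis to the alkyne attacks the internal alkyne carbon (5-exo-dig, Markovnikov) anti to the bromonium ion at the terminal carbon, which closes the furanone ring through O1–C5 and places the new bromine trans to O1, the 5E geometry of the target.

**Compound list**

1 | 1,4-bis(trimethylsilyl)buta-1,3-diyne | C[Si](C)(C)C#CC#C[Si](C)(C)C | starting material
2 | lithium 4-(trimethylsilyl)buta-1,3-diyn-1-ide | [Li]C#CC#C[Si](C)(C)C | intermediate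
3 | buta-1,3-diynyl(trimethyl)silane | C#CC#C[Si](C)(C)C | intermediate
4 | butanal | CCCC=O | starting material
5 | methyl[4-(trimethylsilyl)buta-1,3-diyn-1-yl]zinc | C[Zn]C#CC#C[Si](C)(C)C | intermediate
6 | (4R)-8-(trimethylsilyl)octa-5,7-diyn-4-ol | CCC[C@@H](O)C#CC#C[Si](C)(C)C | intermediate
7 | vinylmagnesium chloride | C=C[Mg]Cl | starting material
8 | N-bromosuccinimide | O=C1CCC(=O)N1Br | starting material
9 | chloromagnesium (4R)-8-(trimethylsilyl)octa-5,7-diyn-4-olate | CCC[C@@H](O[Mg]Cl)C#CC#C[Si](C)(C)C | intermediate
10 | (5R)-4-ethenyl-5-propyl-3-[(trimethylsilyl)ethynyl]-2,5-dihydro-1,2-oxamagnesole | CCC[C@H]1O[Mg]C(C#C[Si](C)(C)C)=C1C=C | intermediate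
11 | (4R,5Z)-6-bromo-5-ethenyl-8-(trimethylsilyl)oct-5-en-7-yn-4-ol | CCC[C@@H](O)/C(C=C)=C(\Br)C#C[Si](C)(C)C | intermediate
12 | (4R,5Z)-6-bromo-5-ethenyloct-5-en-7-yn-4-ol | CCC[C@@H](O)/C(C=C)=C(\Br)C#C | intermediate
13 | (4R,5Z)-6-bromo-5-ethenyloct-5-en-7-yn-4-yl acetate | CCC[C@@H](OC(C)=O)/C(C=C)=C(\Br)C#C | intermediate
14 | (4R,5E)-6-bromo-5-(1,2,4-trioxolan-3-yl)oct-5-en-7-yn-4-yl acetate (epimers at the trioxolane carbon) | CCC[C@@H](OC(C)=O)/C(C1OCOO1)=C(\Br)C#C | intermediate
15 | (2E)-2-[(1R)-1-acetoxybutyl]-3-bromopent-2-en-4-ynal | CCC[C@@H](OC(C)=O)/C(C=O)=C(\Br)C#C | intermediate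
16 | (2E)-2-[(1R)-1-acetoxybutyl]-3-bromopent-2-en-4-ynoic acid | CCC[C@@H](OC(C)=O)/C(C(=O)O)=C(\Br)C#C | intermediate
17 | acetoxyfimbrolide, (1R)-1-[(5E)-4-bromo-5-(bromomethylidene)-2-oxo-2,5-dihydrofuran-3-yl]butyl acetate | CCC[C@@H](OC(C)=O)C1=C(Br)/C(=C\Br)OC1=O | target

**Step count and risks**

Total step count: 8. Longest linear sequence: 8 steps (from 1).

Steps most likely to fail:

Step 3. Capture of the chelated alkenylmagnesium by the bromine electrophile may be incomplete or unselective: excess Grignard reagent competes for NBS, the magnesium alkoxide may be oxidised, or bromine may be delivered through the cumulenic form of the alkynyl-substituted organometallic. Fallback, setting out from 6 and returning at 11: the chelate 10 is generated as in step 3 and quenched with Bu3SnCl (THF, −78 °C → rt) to give the isolable alkenylstannane (4R,5Z)-5-ethenyl-6-(tributylstannyl)-8-(trimethylsilyl)oct-5-en-7-yn-4-ol F1. After purification, F1 is treated with NBS in CH2Cl2 at −78 °C; ipso bromodestannylation with retention should give 11 without any Grignard reagent or alkoxide present.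

Step 8. Bromonium formation on the electron-poor alkyne may be slow, closure may go 6-endo to a bromopyranone, or the bromomethylidene may isomerise under light or bromine radicals. Fallback, setting out from 16 and returning at 17: the alkyne is activated by a metal instead of bromine. Anti oxymercuration with Hg(OCOCF3)2 (CH2Cl2, 0 °C) followed by aqueous KBr should give the alkenylmercurial (1R)-1-[(5E)-4-bromo-5-[(bromomercurio)methylidene]-2-oxo-2,5-dihydrofuran-3-yl]butyl acetate F2, with mercury trans to O1. Bromodemercuration with Br2 in pyridine at 0 °C proceeds with retention and should give 17.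

Step 2. The unbranched, enolisable aldehyde may undergo self-aldol under the zinc catalyst, and enantioselectivity may be insufficient for a single enantiomer. Fallback, setting out from 2 (generated from 1 as in step 1, not quenched) and 4, and returning at 6: 2 is added to butanal in Et2O at −78 °C to give racemic 8-(trimethylsilyl)octa-5,7-diyn-4-ol F3. Oxidation with MnO2 (CH2Cl2, rt) gives the ynone 8-(trimethylsilyl)octa-5,7-diyn-4-one F4. Noyori asymmetric transfer hydrogenation with preformed Ru[(R,R)-TsDPEN](p-cymene) in i-PrOH at rt should give (R)-6, the (R,R) catalyst giving R carbinols from alkynyl ketones.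

**Further compounds**

F1 | step 3 | (4R,5Z)-5-ethenyl-6-(tributylstannyl)-8-(trimethylsilyl)oct-5-en-7-yn-4-ol | CCC[C@@H](O)/C(C=C)=C(\[Sn](CCCC)(CCCC)CCCC)C#C[Si](C)(C)C
F2 | step 8 | (1R)-1-[(5E)-4-bromo-5-[(bromomercurio)methylidene]-2-oxo-2,5-dihydrofuran-3-yl]butyl acetate | CCC[C@@H](OC(C)=O)C1=C(Br)/C(=C\[Hg]Br)OC1=O
F3 | step 2 | racemic 8-(trimethylsilyl)octa-5,7-diyn-4-ol | CCCC(O)C#CC#C[Si](C)(C)C
F4 | step 2 | 8-(trimethylsilyl)octa-5,7-diyn-4-one | CCCC(=O)C#CC#C[Si](C)(C)C
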